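If this flask is run again, the reading to watch is the fraction of substrate left, so I reckoned with that fraction and not with the target made.

all flasks: substrate 0.050 M (fed, over 5.0 min)
- alder: coupling partner 0.055 M; the very flask that is asked about, followed so far; the fed solution adds 0.10 times the starting volume
- flask: coupling partner 0.0550 M; the fed solution adds 0.10 times the starting volume; time 15 h

alder run (percent of the substrate charged)

| time / h | target / % | substrate / % | intermediate / % |
|---|---|---|---|
| 0.833 | 17 | 80 | 10 |
| 1.50 | 22 | 72 | 7 |
| 2.50 | 33 | 60 | 5 |
| 3.00 | 35 | 60 | 5 |

(standard deviation of a reading: 2 percentage points)

- the largest share of what was charged as substrate, at 15 h belongs to (substrate / intermediate / target)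
- the largest share itself, whichever of these holds it, in percent of the substrate charged

1. The alder run is this flask followed so far, and its feed of 5.0 min was far shorter than the spans I used, so I let the clock start at zero.
2. The alder reading at 3.00 h stood at twice the time of the one at 1.50 h, so the two cut equal spans; in logarithms of the fraction left, the first span lost 0.329 and the second lost less, 0.182.
3. A steady first-order loss gives equal amounts in equal spans, but these two stood at a ratio of 0.555, and I supposed that each later span kept that ratio to the one before.
4. The losses then sum to 0.738, and this is the reach, the natural logarithm of the charge over the substrate left when the loss stops.
5. By 15 h, 10.0 spans had passed in this flask, so I committed to 47.9% substrate; the intermediate readings fell from 10% to 5% but then stood flat at 5%, so counting the intermediate as zero at 15 h was my assumption and not a reading, and on that assumption I committed to 52.1% target, a gap of 4.2 percentage points against a scatter of 2 points, whereas with the last intermediate reading kept the target came to 47.1%, less than the substrate.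
6. The forecast stood higher than my figure, with target at 70%, between 57% and 80%: “Target wins under either model”.

    substrate + coupling partner ⇌ intermediate (K = 170 M⁻¹, k = 0.170 M⁻¹ min⁻¹)
    intermediate → target (k = 0.0310 min⁻¹)
    2 coupling partner → homo dimer (k = 0.150 M⁻¹ min⁻¹)

At 15.0 h the flask held 52.6% target and 47.3% substrate, a reach of 0.749 against my 0.738, with homo dimer at 0.0129 M and coupling partner at 0.638% of its own charge. For the neighbour flask charged with 0.014 M of coupling partner, I scaled the reach with that charge to 0.188, which gave 82.9% substrate left. That neighbour flask held 78.0% substrate, a reach of 0.248, with coupling partner, the limiting reagent, at 0.278% of its own charge and target at 22.0%.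

The readings are simulated with made-up constants; the scatter is artificial.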